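Slowness is what we would suspect first: red feeds its coupling partner over 2.0 min on a quarter of amber's free catalyst, while amber has everything in from the start.

| flask | left-handed substrate | right-handed substrate | coupling partner | protic impurity | free catalyst | added ligand | stray impurity | temperature | remark | time |
|---|---|---|---|---|---|---|---|---|---|---|
| east | 0.10 M | 0.10 M | 1.2 equiv (fed, over 2.0 min) | 0.010 M | 0.35 mol% | 1.2 mM | 69 µM | 85 °C | run made earlier; the fed solution adds 0.50 times the starting volume |  |
| south-west | 0.10 M | 0.10 M | 1.2 equiv (fed, over 2.0 min) | 0.010 M | 1.6 mol% | 1.2 mM | 69 µM | 100 °C | run made earlier; the fed solution adds 0.50 times the starting volume |  |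
| red | 0.10 M | 0.10 M | 1.20 equiv (fed, over 2.0 min) | 0.0100 M | 0.5 mol% | 1.2 mM | 69 µM | 100 °C | the fed solution adds 0.50 times the starting volume | 2.0 min |
| amber | 0.10 M | 0.10 M | 1.20 equiv | 0.0100 M | 2 mol% | 1.2 mM | 69 µM | 100 °C | everything together at the start, the whole solution of coupling partner included, so that from the start the volume is larger by 0.50 times the starting volume | 2.0 min |

east run (percent of the left-handed substrate and right-handed substrate together charged)

| time / min | left-handed product / % | right-handed product / % |
|---|---|---|
| 0.333 | 6 | 4 |
| 0.667 | 6 | 7 |
| 1.00 | 14 | 8 |
| 2.00 | 31 | 20 |
| 3.00 | 32 | 22 |
| 4.00 | 32 | 23 |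

south-west run (percent of the left-handed substrate and right-handed substrate together charged)

| time / s | left-handed product / % | right-handed product / % |
|---|---|---|
| 15.0 | 5 | 3 |
| 30.0 | 10 | 5 |
| 50.0 | 14 | 9 |
| 60.0 | 20 | 8 |
| 80.0 | 21 | 15 |
| 90.0 | 25 | 18 |
| 120 | 33 | 22 |

(readings scatter by 1.5 percentage points)

* the winner by share of left-handed product in all that became left-handed product or right-handed product; "neither" if no more than 2 percentage points parts them (red / amber / neither)
* share of left-handed product in all that became left-handed product or right-handed product, red
* share of left-handed product in all that became left-handed product or right-handed product, amber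

- free catalyst is single-handed; left-handed substrate and right-handed substrate are mirror images of each other, charged as a racemate, each of them at the stated concentration
- charges are per starting volume, the dose included; the dosed solution carries all of it
- what was read earlier has a scatter of 1.5 percentage points, one standard deviation

Red's nearest neighbour is south-west, the same dosed flask at 100 °C with 1.6 mol% of free catalyst instead of 0.5 mol%. We follow one molecule of coupling partner: if it reaches a substrate at all, it takes left-handed or right-handed substrate at its fork, and if both routes have the same order in partner and catalyst, the odds are s times c(left-handed substrate)/c(right-handed substrate). Partner and catalyst then cancel, so at given substrate concentrations loading, dilution and feed speed can change how soon a molecule is taken but not which way it goes, and the logarithms of the two remaining fractions stand in the ratio s. Each substrate is half the charge, so its remaining fraction is one minus twice its product reading. South-west at 120 s reads 1.86 and east, at 85 °C, reads 1.66 at 4.00 min, and we keep the mean, 1.76, as the fork ratio, a selectivity factor read through the scatter.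

What can still differ between flasks is how far the substrates went. East levels off at 55.0% of both substrates, below the 60.0% the partner charge allows, so partner is the limiting reagent. If amber ends with 55.0% of the right-handed substrate left, the mean of what the last readings of east and south-west leave, the fork ratio gives a share of 59.1%. If red lags as east did at 2.00 min, with 60.0% left, it gives 59.7%. That gap is within the margin, so we say neither.

The forecast said neither, with 60% for red and 59.5% for amber, on the ground that “the share barely drifts with conversion”; our amber stands a little lower.

The simulation gives 58.8% for red and 58.3% for amber, so the answer is neither.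

    coupling partner + free catalyst + left-handed substrate → free catalyst + left-handed product (k = 17000 L² mol⁻² s⁻¹, Ea = 9.00 kJ mol⁻¹)
    coupling partner + free catalyst + right-handed substrate → free catalyst + right-handed product (k = 10000 L² mol⁻² s⁻¹, Ea = 11.0 kJ mol⁻¹)
    coupling partner + protic impurity → quenched reagent (k = 15.0 L mol⁻¹ s⁻¹, Ea = 55.0 kJ mol⁻¹)
    free catalyst + added ligand ⇌ idle complex, settled at all times (K = 270 L mol⁻¹, ΔH = −26.0 kJ mol⁻¹)
    free catalyst + stray impurity → spent catalyst (k = 58000 L mol⁻¹ s⁻¹, Ea = 44.0 kJ mol⁻¹)
    (constants at 100 °C)

In red, with the other concentrations as charged, partner has a half-life of 0.82 s on the left-handed route and 1.4 s on the right-handed one, against 4.62 s towards quenched reagent, and the dose lasts far longer than any of these. The remaining fractions give a fork ratio of 1.70 in red and 1.70 in amber, and our 1.76, applied to the neighbour of amber with 0.300 equiv of partner and 89% of its right-handed substrate left, gives 62.8%, where that flask stands at 62.0%.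

All runs were generated by integration for an exercise, noise included.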